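**Retrosynthetic overview** (chroman numbering: O1, C2, C3, C4, C4a, C5–C8, C8a; ring A = benzene ring, ring B = dihydropyran ring; side-chain carbons primed, counted from C2)
1. The strategy rests on ring A carrying the ether oxygen O1 on C8a directly beside the methyl-bearing C8: a nucleophile/electrophile pair on adjacent carbons, which an aryne across C8–C8a can take up in one operation.
2. Side chain: O–Si cleavage last; C5'–C6' from an allylic bromide and lithiated geranyl phenyl sulfone with reductive desulfonylation; C5' is functionalised by SeO2 oxidation of the (E)-methyl of a prenyl terminus.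
3. Key disconnection: O1–C8a and C8–CH3 lead back to a chloroarene (Cl on C8a, H on C8) with a tertiary alcohol tethered at C4a; the alkoxide and iodomethane add across the aryne.
4. C4–C4a: B-alkyl Suzuki–Miyaura coupling of the 9-BBN adduct of (R)-linalool (source of the C2 stereocentre) with silylated 3-bromo-4-chloro-2-methylphenol.
5. Ring order: ring A is bought as the phenol; ring B is the only ring formed (step 4).

Key step: step 4

Assumption: (R)-(−)-linalool of high enantiomeric purity is used; no step breaks a bond at this carbon, so the target should have the enantiomeric purity of the linalool.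

**Step 1**
Reactants: 1 3-bromo-2-methylphenol
Product: 2 3-bromo-4-chloro-2-methylphenol
Conditions: SO2Cl2 (1.05 equiv), Ph2S (cat.), AlCl3 (cat.), CH2Cl2, 0 °C → rt
Reagents that add atoms: sulfuryl chloride, O=S(=O)(Cl)Cl
Why: Electrophilic aromatic chlorination directed by the hydroxyl group should go para to it (C4), since the sulfide/AlCl3-modified reagent is too bulky for the ortho site C6, as in the para-chlorination of cresols and xylenols whose para position is flanked by a substituent.

**Step 2**
Reactants: 2 3-bromo-4-chloro-2-methylphenol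
Product: 3 (3-bromo-4-chloro-2-methylphenoxy)triisopropylsilane
Conditions: TIPSCl, imidazole, DMF, rt
Reagents that add atoms: triisopropylsilyl chloride, CC(C)[Si](Cl)(C(C)C)C(C)C
Why: Silylation of the phenol (substitution at silicon, imidazole as base and silyl carrier) should be routine, and the bulky silyl ether is chosen because it tolerates organolithiums and screens the ring hydrogen next to oxygen in step 4.

**Step 3**
Reactants: 4 (R)-linalool; 3 (3-bromo-4-chloro-2-methylphenoxy)triisopropylsilane
Product: 6 (R)-1-[6-chloro-2-methyl-3-(triisopropylsilyloxy)phenyl]-3,7-dimethyloct-6-en-3-ol, via B-alkyl borane 5 (not isolated)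
Conditions: 9-BBN (1.5 equiv), THF, 0 °C → rt; then 3, Pd(dppf)Cl2 (5 mol%), K3PO4 (3 M aq.), THF/DMF, 65 °C
Reagents that add atoms: 9-borabicyclo[3.3.1]nonane (9-BBN), B1C2CCCC1CCC2 (its boron stays only in 5)
Why: 9-BBN should hydroborate only the monosubstituted vinyl group, anti-Markovnikov, and the B-alkyl borane should then undergo B-alkyl Suzuki–Miyaura coupling at C–Br, into which dppf-ligated zerovalent palladium inserts much faster than into C–Cl, while the carbinol stereocentre takes no part and keeps its configuration (any O–B bond formed by excess 9-BBN at the tertiary hydroxyl is hydrolysed by the aqueous base).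

**Step 4**
Reactants: 6 (R)-1-[6-chloro-2-methyl-3-(triisopropylsilyloxy)phenyl]-3,7-dimethyloct-6-en-3-ol
Product: 10 (R)-2,5,8-trimethyl-2-(4-methylpent-3-en-1-yl)-6-(triisopropylsilyloxy)chroman, via dilithio species 7 (not isolated), via aryne lithium alkoxide 8 (not isolated), via lithiated chroman 9 (not isolated)
Conditions: s-BuLi (2.2 equiv), THF, −78 °C; warm to −20 °C; then MeI (3 equiv), −78 °C → rt
Reagents that add atoms: iodomethane, CI; sec-butyllithium, CCC(C)[Li] (lithium only in 7, 8 and 9)
Why: The first equivalent of s-BuLi should form the lithium alkoxide and the second should remove C8–H, the only hydrogen ortho to chlorine; on warming the ortho-chloro aryllithium loses LiCl to give the C8–C8a aryne, the tethered alkoxide adds at C8a, and the aryllithium left on C8, now ortho to the new ether oxygen, is methylated by MeI. This is the known base-induced aryne cyclisation of a tethered oxygen nucleophile with electrophilic capture of the resulting aryl anion, a tertiary lithium alkoxide being a less common nucleophile in it. Ring B closes in a six-membered exo mode (6-exo-dig on the in-plane aryne bond: O1–C8a forms and C8 stays outside the new ring). No stereocentre is formed, and C2 keeps the (R) configuration of linalool because its oxygen acts as the nucleophile and the C2–O bond is never broken. The step needs site-selective deprotonation and regioselective addition: chlorine on C8a has a single ortho hydrogen and C7–H is screened by the triisopropylsilyl group, and the four-atom tether from C4a can deliver oxygen only to C8a, since attack at C8 would require a meta-bridged ring. An alkyllithium is used in place of a lithium amide so that no N–H acid is present to protonate C8–Li before MeI is added.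

**Step 5**
Reactants: 10 (R)-2,5,8-trimethyl-2-(4-methylpent-3-en-1-yl)-6-(triisopropylsilyloxy)chroman
Product: 12 (R,E)-2-methyl-5-[2,5,8-trimethyl-6-(triisopropylsilyloxy)chroman-2-yl]pent-2-en-1-ol, via over-oxidised enal 11 (not isolated)
Conditions: SeO2 (0.3 equiv), t-BuOOH (2 equiv), salicylic acid (0.1 equiv), CH2Cl2, rt; then NaBH4, MeOH, 0 °C
Reagents that add atoms: tert-butyl hydroperoxide, CC(C)(C)OO (terminal oxidant; the oxygen is passed on by SeO2, O=[Se]=O)
Why: Allylic oxidation by SeO2 (ene reaction, then [2,3]-sigmatropic shift) attacks the more substituted alkene terminus at the methyl group trans to the chain, so the (E)-allylic alcohol should result, and NaBH4 returns any enal formed by over-oxidation to the same alcohol by 1,2-reduction.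

**Step 6**
Reactants: 12 (R,E)-2-methyl-5-[2,5,8-trimethyl-6-(triisopropylsilyloxy)chroman-2-yl]pent-2-en-1-ol
Product: 13 (R,E)-2-(5-bromo-4-methylpent-3-en-1-yl)-2,5,8-trimethyl-6-(triisopropylsilyloxy)chroman
Conditions: CBr4, PPh3, CH2Cl2, 0 °C
Reagents that add atoms: carbon tetrabromide, BrC(Br)(Br)Br
Why: The Appel reaction, an SN2 displacement of the alkoxyphosphonium ion by bromide at the primary allylic carbon, should give the (E)-bromide without allylic transposition and without touching the silyl ether.

**Step 7**
Reactants: 14 geranyl bromide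
Product: 15 geranyl phenyl sulfone, (E)-[(3,7-dimethylocta-2,6-dien-1-yl)sulfonyl]benzene
Conditions: PhSO2Na, DMF, rt
Reagents that add atoms: sodium benzenesulfinate, [Na+].[O-]S(=O)c1ccccc1
Why: S-Alkylation of the sulfinate by SN2 displacement of the primary allylic bromide should give the sulfone with the (E) geometry intact.

**Step 8**
Reactants: 15 geranyl phenyl sulfone; 13 (R,E)-2-(5-bromo-4-methylpent-3-en-1-yl)-2,5,8-trimethyl-6-(triisopropylsilyloxy)chroman
Product: 17 (R)-2,5,8-trimethyl-2-[(3E,7E)-4,8,12-trimethyl-6-(phenylsulfonyl)trideca-3,7,11-trien-1-yl]-6-(triisopropylsilyloxy)chroman (both C6' epimers), via lithiated sulfone 16 (not isolated)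
Conditions: n-BuLi (1.05 equiv), THF, −78 °C; then 13, −78 → −20 °C
Reagents that add atoms: n-butyllithium, CCCC[Li] (lithium only in 16)
Why: Alkylation of the sulfone-stabilised allylic carbanion, which reacts at the carbon alpha to sulfur, with the primary allylic bromide by SN2 should form the C5'–C6' bond with both alkene geometries intact; C6' forms as both epimers, which does not matter because step 9 removes the sulfonyl group.

**Step 9**
Reactants: 17 (R)-2,5,8-trimethyl-2-[(3E,7E)-4,8,12-trimethyl-6-(phenylsulfonyl)trideca-3,7,11-trien-1-yl]-6-(triisopropylsilyloxy)chroman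
Product: 18 (R)-2,5,8-trimethyl-2-[(3E,7E)-4,8,12-trimethyltrideca-3,7,11-trien-1-yl]-6-(triisopropylsilyloxy)chroman
Conditions: Pd(dppp)Cl2 (10 mol%), LiBHEt3 (2.5 equiv), THF, 0 °C → rt
Reagents that add atoms: none
Why: In this palladium-catalysed reductive desulfonylation, zerovalent palladium formed from Pd(dppp)Cl2 and hydride ionises the allylic sulfone to a π-allyl complex and hydride is delivered to the less substituted terminus C6', which should leave the trisubstituted (E)-alkene C7'=C8' in place.

**Step 10**
Reactants: 18 (R)-2,5,8-trimethyl-2-[(3E,7E)-4,8,12-trimethyltrideca-3,7,11-trien-1-yl]-6-(triisopropylsilyloxy)chroman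
Product: 19 (R)-2,5,8-trimethyl-2-[(3E,7E)-4,8,12-trimethyltrideca-3,7,11-trien-1-yl]chroman-6-ol (CID5282348)
Conditions: TBAF, AcOH, THF, 0 °C → rt, under argon
Reagents that add atoms: none
Why: Fluoride cleaves the aryl O–Si bond (desilylation), and the acetic acid buffer keeps the released chromanol protonated and so less prone to air oxidation, with nothing else in the molecule affected.

**Compound list**
1 | 3-bromo-2-methylphenol | Cc1c(O)cccc1Br | starting material
2 | 3-bromo-4-chloro-2-methylphenol | Cc1c(O)ccc(Cl)c1Br | intermediate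
3 | (3-bromo-4-chloro-2-methylphenoxy)triisopropylsilane | Cc1c(O[Si](C(C)C)(C(C)C)C(C)C)ccc(Cl)c1Br | intermediate
4 | (R)-linalool | CC(C)=CCC[C@](O)(C)C=C | starting material
5 | (S)-1-(9-borabicyclo[3.3.1]nonan-9-yl)-3,7-dimethyloct-6-en-3-ol (same spatial arrangement as 4; the descriptor changes only through CIP priorities) | CC(C)=CCC[C@](O)(C)CCB1C2CCCC1CCC2 | intermediate
6 | (R)-1-[6-chloro-2-methyl-3-(triisopropylsilyloxy)phenyl]-3,7-dimethyloct-6-en-3-ol | CC(C)=CCC[C@](O)(C)CCc1c(C)c(O[Si](C(C)C)(C(C)C)C(C)C)ccc1Cl | intermediate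
7 | lithium (R)-alkoxide of 6 lithiated at the ring carbon next to chlorine (C8) | CC(C)=CCC[C@](O[Li])(C)CCc1c(C)c(O[Si](C(C)C)(C(C)C)C(C)C)cc([Li])c1Cl | intermediate
8 | C8–C8a aryne bearing the tethered lithium (R)-alkoxide | CC(C)=CCC[C@](O[Li])(C)CCC1=C(C)C(O[Si](C(C)C)(C(C)C)C(C)C)=CC#C1 | intermediate
9 | (R)-8-lithio-2,5-dimethyl-2-(4-methylpent-3-en-1-yl)-6-(triisopropylsilyloxy)chroman | CC(C)=CCC[C@]1(C)CCc2c(C)c(O[Si](C(C)C)(C(C)C)C(C)C)cc([Li])c2O1 | intermediate
10 | (R)-2,5,8-trimethyl-2-(4-methylpent-3-en-1-yl)-6-(triisopropylsilyloxy)chroman | CC(C)=CCC[C@]1(C)CCc2c(C)c(O[Si](C(C)C)(C(C)C)C(C)C)cc(C)c2O1 | intermediate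
11 | (R,E)-2-methyl-5-[2,5,8-trimethyl-6-(triisopropylsilyloxy)chroman-2-yl]pent-2-enal | O=C/C(C)=C/CC[C@]1(C)CCc2c(C)c(O[Si](C(C)C)(C(C)C)C(C)C)cc(C)c2O1 | intermediate
12 | (R,E)-2-methyl-5-[2,5,8-trimethyl-6-(triisopropylsilyloxy)chroman-2-yl]pent-2-en-1-ol | OC/C(C)=C/CC[C@]1(C)CCc2c(C)c(O[Si](C(C)C)(C(C)C)C(C)C)cc(C)c2O1 | intermediate
13 | (R,E)-2-(5-bromo-4-methylpent-3-en-1-yl)-2,5,8-trimethyl-6-(triisopropylsilyloxy)chroman | BrC/C(C)=C/CC[C@]1(C)CCc2c(C)c(O[Si](C(C)C)(C(C)C)C(C)C)cc(C)c2O1 | intermediate
14 | geranyl bromide | CC(C)=CCC/C(C)=C/CBr | starting material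
15 | geranyl phenyl sulfone | CC(C)=CCC/C(C)=C/CS(=O)(=O)c1ccccc1 | intermediate
16 | alpha-lithiated geranyl phenyl sulfone | CC(C)=CCC/C(C)=C/C([Li])S(=O)(=O)c1ccccc1 | intermediate
17 | (R)-2,5,8-trimethyl-2-[(3E,7E)-4,8,12-trimethyl-6-(phenylsulfonyl)trideca-3,7,11-trien-1-yl]-6-(triisopropylsilyloxy)chroman, both C6' epimers | CC(C)=CCC/C(C)=C/C(C/C(C)=C/CC[C@]1(C)CCc2c(C)c(O[Si](C(C)C)(C(C)C)C(C)C)cc(C)c2O1)S(=O)(=O)c1ccccc1 | intermediate
18 | (R)-2,5,8-trimethyl-2-[(3E,7E)-4,8,12-trimethyltrideca-3,7,11-trien-1-yl]-6-(triisopropylsilyloxy)chroman | CC(C)=CCC/C(C)=C/CC/C(C)=C/CC[C@]1(C)CCc2c(C)c(O[Si](C(C)C)(C(C)C)C(C)C)cc(C)c2O1 | intermediate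
19 | (R)-2,5,8-trimethyl-2-[(3E,7E)-4,8,12-trimethyltrideca-3,7,11-trien-1-yl]chroman-6-ol | CC(C)=CCC/C(C)=C/CC/C(C)=C/CC[C@]1(C)CCc2c(C)c(O)cc(C)c2O1 | target

**Total step count:** 10
**Longest linear sequence:** 9 steps (steps 1–6 and 8–10, from 1); step 7 is a one-step branch.

**Steps most likely to fail**

Step 4. Lithiation may occur at a benzylic site in place of C8. The aryne may be captured by the alkyllithium or by a second aryllithium in place of the hindered tertiary alkoxide. The C8 anion may be protonated before methylation. The fallback sets out from 6 and separates the two bond formations. Palladium-catalysed intramolecular C–O coupling of the tertiary alcohol with the aryl chloride (Pd(OAc)2, 2-(di-tert-butylphosphino)-1,1'-binaphthyl, Cs2CO3, toluene, 80 °C) should close ring B to (R)-2,5-dimethyl-2-(4-methylpent-3-en-1-yl)-6-(triisopropylsilyloxy)chroman F1. Directed ortho-lithiation of F1 at C8, beside the ring oxygen (s-BuLi, TMEDA, Et2O, −78 → 0 °C; C7 is screened by the silyl group), followed by MeI returns to the route at 10. F1 is also what a prematurely protonated key step would deliver, so such material can be recycled the same way.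

Step 3. Oxidative addition and transmetalation may be slow at the C–Br bond flanked by methyl and chlorine. Insertion into C–Cl may compete, the alkylborane may decompose, and aqueous base may partly remove the silyl ether. The fallback sets out from 3 and 4. A Heck reaction (Pd(OAc)2, n-Bu4NCl, NaHCO3, DMF, 90 °C) should arylate the terminal vinyl carbon of linalool; the carbinol carbon has no hydrogen, so only the styrene can form. This gives (R,E)-1-[6-chloro-2-methyl-3-(triisopropylsilyloxy)phenyl]-3,7-dimethylocta-1,6-dien-3-ol F2. Diimide reduction (2-nitrobenzenesulfonyl hydrazide, Et3N, CH2Cl2, rt) then saturates the disubstituted styrene double bond in preference to the trisubstituted one and leaves C–Cl alone, returning to the route at 6.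

Step 5. Oxidation may go to the allylic methylene or the (Z)-methyl, conversion may stall, and the electron-rich chroman may be damaged by the oxidant. The fallback sets out from 10, whose only alkene is the prenyl terminus. Lemieux–Johnson cleavage (OsO4 cat., NaIO4, 2,6-lutidine, dioxane/H2O) should give (S)-3-[2,5,8-trimethyl-6-(triisopropylsilyloxy)chroman-2-yl]propanal F3 (same spatial arrangement; the descriptor changes through CIP priorities). A Wittig reaction with the stabilised ylide Ph3P=C(CH3)CO2Et (toluene, 80 °C) should give ethyl (R,E)-2-methyl-5-[2,5,8-trimethyl-6-(triisopropylsilyloxy)chroman-2-yl]pent-2-enoate F4 with (E) selectivity. Reduction with i-Bu2AlH (CH2Cl2, −78 °C) returns to the route at 12.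

**Further compounds**
F1 | step 4 | (R)-2,5-dimethyl-2-(4-methylpent-3-en-1-yl)-6-(triisopropylsilyloxy)chroman | CC(C)=CCC[C@]1(C)CCc2c(C)c(O[Si](C(C)C)(C(C)C)C(C)C)ccc2O1
F2 | step 3 | (R,E)-1-[6-chloro-2-methyl-3-(triisopropylsilyloxy)phenyl]-3,7-dimethylocta-1,6-dien-3-ol | CC(C)=CCC[C@](O)(C)/C=C/c1c(C)c(O[Si](C(C)C)(C(C)C)C(C)C)ccc1Cl
F3 | step 5 | (S)-3-[2,5,8-trimethyl-6-(triisopropylsilyloxy)chroman-2-yl]propanal | O=CCC[C@]1(C)CCc2c(C)c(O[Si](C(C)C)(C(C)C)C(C)C)cc(C)c2O1
F4 | step 5 | ethyl (R,E)-2-methyl-5-[2,5,8-trimethyl-6-(triisopropylsilyloxy)chroman-2-yl]pent-2-enoate | CCOC(=O)/C(C)=C/CC[C@]1(C)CCc2c(C)c(O[Si](C(C)C)(C(C)C)C(C)C)cc(C)c2O1
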